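## Structural features

The target is a 4H-chromen-4-one. Benzene ring A (C4a, C5–C8, C8a) is fused to 4-pyranone ring C (O1, C2, C3, C4). Ring B, a 3,4-dimethoxyphenyl group, is joined through C1' to C3, and a 3-methylbut-2-enyl (prenyl) ether sits on the oxygen at C7. There is no stereocentre and no stereogenic double bond, since the prenyl alkene carries two methyl groups, so the problem is one of connectivity only. The aryl prenyl ether is the fragile group: Brønsted and Lewis acids cleave it, heat rearranges it, and its electron-rich trisubstituted alkene is attacked by electrophilic halogen and by electrophilic oxidants. C2 of the pyranone is a vinylogous ester carbon that opens with hydroxide or amines, so the finished ring C should not see strong nucleophilic base. The real difficulty is to place ring B on C3, the carbon next to the carbonyl, and to close ring C under conditions the prenyl ether tolerates. The key step exploits the C3–C4 bond of ring C. With water added across C2=C3 (hydroxyl on C3), C4 is a ketone and C3 a tertiary carbinol, an α-ketol. Both carbons then derive from carbonyl groups: C4 from an aldehyde on ring A and C3 from the aryl ketone that carries ring B. These two electrophilic carbons can be joined only by reversing the polarity of one of them. O1 and C2 then reduce to a phenol oxygen and a phenacyl CH2.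

## Logic of the disconnections

6 to 5: the C2=C3 double bond is removed by adding water across it, hydroxyl on C3. This costs one step forward but exposes the α-ketol C3(OH)–C4(=O), the retron for a benzoin-type union. The forward step must dehydrate a tertiary alcohol that has β-hydrogens only on C2, so the alkene can form in one direction only. It must run near neutrality because of the prenyl ether.

5 to 4: the C3–C4 bond is cut, which opens ring C at a carbon–carbon bond instead of at O1. The gain is large: the bicyclic core with its fully substituted C3 falls back to an open keto aldehyde in which C4 is a formyl carbon on ring A and C3 is the carbonyl carbon of an aryl ketone on ring B. In one sentence, the plan is a carbene-catalysed intramolecular crossed benzoin closure of 4 at C3–C4. The forward step must turn the aldehyde carbon of 4 into a nucleophile while the ketone stays the acceptor. It must also outrun the aldol reaction of the CH2 between O1 and the ketone.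

4 to 2 and 3: the O1–C2 bond is cut, an ether between a phenol oxygen and a primary carbon next to a ketone. This divides the molecule into its ring A half and its ring B half, and 3 is commercial. The forward alkylation must stop at the ether and not go on to an aldol ring closure, which calls for a weak base and room temperature.

2 to 1: the O–CH2 bond of the prenyl ether is cut, leading to 1 and a prenyl halide. The ether is put on first because every later step is base-mediated or neutral. The forward step must alkylate the hydroxyl para to the formyl group and leave the ortho hydroxyl, which is tied up in a hydrogen bond to the aldehyde.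

## Other disconnections considered

Alternative 1: the one-carbon unit C2 is cut out (bonds O1–C2 and C2–C3), which leads back to the deoxybenzoin 1-(2,4-dihydroxyphenyl)-2-(3,4-dimethoxyphenyl)ethan-1-one A1. This is the route that comes to mind first. Forward, resorcinol is acylated with (3,4-dimethoxyphenyl)acetic acid in hot BF3·OEt2 to give A1. Formylation and ring closure with DMF/MsCl/BF3·OEt2 then give 7-hydroxy-3-(3,4-dimethoxyphenyl)-4H-chromen-4-one A2, which is prenylated last. It would be about as short as the chosen plan. It closes ring C at the heteroatom, and its hot Lewis acid steps rule out an early prenyl ether, so all selectivity questions move to a final alkylation of A2. The chosen plan is preferred because its ring closure is a by-product-free isomerisation, and all its steps are mild enough to carry the prenyl ether from step 1.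

Alternative 2: the C3–C1' bond is cut. Forward, 3-iodo-7-[(3-methylbut-2-en-1-yl)oxy]-4H-chromen-4-one A5 is coupled with (3,4-dimethoxyphenyl)boronic acid using Pd(PPh3)4 (zerovalent palladium). A5 comes from 1-{2-hydroxy-4-[(3-methylbut-2-en-1-yl)oxy]phenyl}ethan-1-one A3 through the enaminone (E)-3-(dimethylamino)-1-{2-hydroxy-4-[(3-methylbut-2-en-1-yl)oxy]phenyl}prop-2-en-1-one A4 and ring closure with iodine. The step count is the same as in the chosen plan, but ring C is again closed at O1–C2. Electrophilic iodine must also discriminate between the enaminone and the electron-rich prenyl alkene. A precious metal, a boronic acid and stoichiometric halogen are spent on a bond that the chosen plan gets from an organocatalytic isomerisation.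

Alternative 3: the C3–C1' bond is formed by a 1,2-shift of ring B from C2. This leads back to the chalcone (E)-3-(3,4-dimethoxyphenyl)-1-{2-hydroxy-4-[(3-methylbut-2-en-1-yl)oxy]phenyl}prop-2-en-1-one A6, made from A3 and 3,4-dimethoxybenzaldehyde. Forward, Tl(NO3)3 (trivalent thallium) in methanol with trimethyl orthoformate triggers the oxidative aryl migration. This gives the acetal 2-(3,4-dimethoxyphenyl)-1-{2-hydroxy-4-[(3-methylbut-2-en-1-yl)oxy]phenyl}-3,3-dimethoxypropan-1-one A7, and acid then closes ring C with loss of methanol. The oxidant is a soft electrophile that should attack the trisubstituted prenyl alkene at least as readily as the enone. The free ortho hydroxyl of A6 normally has to be masked to avoid other ring closures, and the acid closure endangers the prenyl ether. The prenyl group would therefore go on last, with protecting-group steps added, so the route becomes longer and uses a toxic heavy metal.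

Key step: step 3

Remark: 5 is made and used as the racemate, because its only stereocentre (C3) becomes sp2 in step 4. Compounds 1 and 3 and prenyl bromide are taken as commercial.

## Route

Step 1
Reactants: 1 2,4-dihydroxybenzaldehyde
Product: 2 2-hydroxy-4-[(3-methylbut-2-en-1-yl)oxy]benzaldehyde
Conditions: prenyl bromide (1.05 equiv), K2CO3 (1.05 equiv), acetone, rt to 40 °C
Reagents that add atoms: prenyl bromide (1-bromo-3-methylbut-2-ene), CC(C)=CCBr
Why: Williamson etherification by SN2 at the primary allylic carbon. The hydroxyl para to the formyl group is the more acidic and the more accessible, while the ortho hydroxyl is held in a hydrogen bond to the aldehyde oxygen, so one equivalent of base and halide should alkylate the para oxygen selectively.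

Step 2
Reactants: 2 2-hydroxy-4-[(3-methylbut-2-en-1-yl)oxy]benzaldehyde; 3 2-bromo-1-(3,4-dimethoxyphenyl)ethan-1-one
Product: 4 2-[2-(3,4-dimethoxyphenyl)-2-oxoethoxy]-4-[(3-methylbut-2-en-1-yl)oxy]benzaldehyde
Conditions: 3 (1.05 equiv), K2CO3 (1.5 equiv), acetone, rt
Reagents that add atoms: none
Why: Williamson etherification of the remaining phenol with an α-bromo ketone, a very reactive SN2 electrophile, forms the O1–C2 bond. Room temperature and a carbonate base are chosen so that the new O–CH2–C(=O) methylene does not condense with the neighbouring aldehyde.

Step 3
Reactants: 4 2-[2-(3,4-dimethoxyphenyl)-2-oxoethoxy]-4-[(3-methylbut-2-en-1-yl)oxy]benzaldehyde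
Product: 5 rac-3-(3,4-dimethoxyphenyl)-3-hydroxy-7-[(3-methylbut-2-en-1-yl)oxy]-2,3-dihydro-4H-chromen-4-one
Conditions: 2-(pentafluorophenyl)-6,7-dihydro-5H-pyrrolo[2,1-c][1,2,4]triazol-2-ium tetrafluoroborate (15 mol%), DBU (12 mol%), degassed THF (0.05 M), rt, Ar
Reagents that add atoms: none
Why: The triazolylidene freed from the azolium salt adds to the aldehyde carbon of 4, and proton transfer gives the Breslow enaminol, in which this carbon (the future C4) is nucleophilic. This acyl anion equivalent attacks the aryl ketone carbonyl (the future C3) in a 6-exo-trig closure that forms the C3–C4 bond and ring C; proton transfer and loss of the carbene then release ketol 5 and regenerate the catalyst. The closest known reaction type is the carbene-catalysed intramolecular crossed aldehyde–ketone benzoin reaction of 2-(2-oxoalkoxy)benzaldehydes to 3-hydroxychroman-4-ones. The new stereocentre C3 is formed without control by the achiral catalyst, as the racemate, which is acceptable because step 4 removes it. The donor and acceptor roles are fixed by the substrate, since only the aldehyde carbon bears the hydrogen needed to form the enaminol, and the six-membered closure should outrun aldehyde dimerisation at this dilution. The competing base-mediated aldol of the C2 methylene onto the aldehyde is held back by using an acidic N-pentafluorophenyl azolium with less base than azolium, so that almost no free amidine is present. The product has no hydrogen on C3 and so cannot epimerise or enolise toward O1.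

Step 4
Reactants: 5 rac-3-(3,4-dimethoxyphenyl)-3-hydroxy-7-[(3-methylbut-2-en-1-yl)oxy]-2,3-dihydro-4H-chromen-4-one
Product: 6 3-(3,4-dimethoxyphenyl)-7-[(3-methylbut-2-en-1-yl)oxy]-4H-chromen-4-one (7-prenyloxy-3',4'-dimethoxyisoflavone)
Conditions: Burgess reagent (methyl N-(triethylammoniosulfonyl)carbamate, 1.5 equiv), THF, 50–60 °C
Reagents that add atoms: none
Why: Burgess dehydration: the tertiary alcohol becomes a sulfamate ester that loses the elements of water by thermal syn elimination. The only β-hydrogens are on C2, so the alkene can form only as C2=C3, which completes the conjugated 4-pyranone. The neutral conditions should leave the prenyl ether and the methyl ethers untouched.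

## Compound list

1 | 2,4-dihydroxybenzaldehyde | O=Cc1ccc(O)cc1O | starting material
2 | 2-hydroxy-4-[(3-methylbut-2-en-1-yl)oxy]benzaldehyde | CC(C)=CCOc1ccc(C=O)c(O)c1 | intermediate
3 | 2-bromo-1-(3,4-dimethoxyphenyl)ethan-1-one | COc1ccc(C(=O)CBr)cc1OC | starting material
4 | 2-[2-(3,4-dimethoxyphenyl)-2-oxoethoxy]-4-[(3-methylbut-2-en-1-yl)oxy]benzaldehyde | COc1ccc(C(=O)COc2cc(OCC=C(C)C)ccc2C=O)cc1OC | intermediate
5 | rac-3-(3,4-dimethoxyphenyl)-3-hydroxy-7-[(3-methylbut-2-en-1-yl)oxy]-2,3-dihydro-4H-chromen-4-one (racemate) | COc1ccc(C2(O)COc3cc(OCC=C(C)C)ccc3C2=O)cc1OC | intermediate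
6 | 3-(3,4-dimethoxyphenyl)-7-[(3-methylbut-2-en-1-yl)oxy]-4H-chromen-4-one | COc1ccc(-c2coc3cc(OCC=C(C)C)ccc3c2=O)cc1OC | target

## Step count and least certain steps

Total step count: 4. Longest linear sequence: 4 steps (1 to 2 to 4 to 5 to 6); 3 enters in step 2.

Step 3 (key step). The most likely failure is that ring closure through the Breslow intermediate is slow. Both carbonyl groups are deactivated by alkoxy donors, so carbene addition to the 2,4-dialkoxybenzaldehyde and attack on the dimethoxyphenyl ketone are both slowed. The base-mediated aldol of the C2 methylene onto the aldehyde, which closes a five-membered furan ring, could then take over, as could air oxidation of the enaminol. The fallback forms the same C3–C4 bond with normal polarity, making C3 the nucleophile as an enamine carbon. It sets out from 2. Commercial (3,4-dimethoxyphenyl)acetaldehyde and morpholine are condensed (toluene, molecular sieves) to the enamine 4-[(E)-2-(3,4-dimethoxyphenyl)ethenyl]morpholine F1. F1 is stirred with 2 in toluene at rt. Its β-carbon adds to the aldehyde and the phenol traps the iminium ion, which should give 3-(3,4-dimethoxyphenyl)-2-(morpholin-4-yl)-7-[(3-methylbut-2-en-1-yl)oxy]-3,4-dihydro-2H-chromen-4-ol F2 as a mixture of racemic diastereomers. Oxidation of the benzylic alcohol (Dess–Martin periodinane, NaHCO3, CH2Cl2) gives 3-(3,4-dimethoxyphenyl)-2-(morpholin-4-yl)-7-[(3-methylbut-2-en-1-yl)oxy]-2,3-dihydro-4H-chromen-4-one F3. F3 should lose morpholine by β-elimination on brief warming with acetic acid, and the fallback returns to the route at 6.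

Step 4. The most likely failure is ionisation of the activated tertiary benzylic ester instead of concerted syn elimination. That would be followed by a 1,2-shift with ring contraction, or the hindered, hydrogen-bonded tertiary hydroxyl may fail to be sulfonylated at all. The fallback separates activation from elimination and uses a base-induced anti elimination. It sets out from 5. MsCl and Et3N in CH2Cl2 at −20 °C (sulfene pathway, which accepts tertiary alcohols) should give rac-3-(3,4-dimethoxyphenyl)-7-[(3-methylbut-2-en-1-yl)oxy]-4-oxo-3,4-dihydro-2H-chromen-3-yl methanesulfonate F4. DBU in toluene at 60 °C then removes the axial hydrogen on C2, and the fallback returns to the route at 6.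

Step 2. The most likely failure is further reaction of the product under the alkylation conditions: aldol ring closure of its active methylene onto the aldehyde, followed by loss of water, which consumes the keto aldehyde. The fallback introduces the ketone only after the ether bond is made. It sets out from 2. 3,4-Dimethoxybenzaldehyde is converted with trimethylsulfonium iodide and KOH (Corey–Chaykovsky reaction) into rac-2-(3,4-dimethoxyphenyl)oxirane F5. The phenoxide of 2 (K2CO3 0.2 equiv, DMF, 70 °C) opens F5 at the terminal carbon to give rac-2-[2-(3,4-dimethoxyphenyl)-2-hydroxyethoxy]-4-[(3-methylbut-2-en-1-yl)oxy]benzaldehyde F6. Oxidation of the secondary benzylic alcohol (Dess–Martin periodinane, NaHCO3, CH2Cl2, 0 °C) returns to the route at 4.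

Step 1. The most likely failure is loss of regiocontrol: alkylation of both hydroxyls, or C-alkylation of the electron-rich ring by the allylic halide. The fallback replaces the SN2 alkylation by a redox condensation. It sets out from 1. A Mitsunobu reaction with 3-methylbut-2-en-1-ol (PPh3, diisopropyl azodicarboxylate, THF, 0 °C) should engage only the more acidic, non-chelated para hydroxyl and returns to the route at 2 without a new intermediate.

## Further compounds

F1 | step 3 | 4-[(E)-2-(3,4-dimethoxyphenyl)ethenyl]morpholine | COc1ccc(/C=C/N2CCOCC2)cc1OC
F2 | step 3 | 3-(3,4-dimethoxyphenyl)-2-(morpholin-4-yl)-7-[(3-methylbut-2-en-1-yl)oxy]-3,4-dihydro-2H-chromen-4-ol (mixture of racemic diastereomers) | COc1ccc(C2C(O)c3ccc(OCC=C(C)C)cc3OC2N2CCOCC2)cc1OC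
F3 | step 3 | 3-(3,4-dimethoxyphenyl)-2-(morpholin-4-yl)-7-[(3-methylbut-2-en-1-yl)oxy]-2,3-dihydro-4H-chromen-4-one (mixture of racemic diastereomers) | COc1ccc(C2C(=O)c3ccc(OCC=C(C)C)cc3OC2N2CCOCC2)cc1OC
F4 | step 4 | rac-3-(3,4-dimethoxyphenyl)-7-[(3-methylbut-2-en-1-yl)oxy]-4-oxo-3,4-dihydro-2H-chromen-3-yl methanesulfonate | COc1ccc(C2(OS(C)(=O)=O)COc3cc(OCC=C(C)C)ccc3C2=O)cc1OC
F5 | step 2 | rac-2-(3,4-dimethoxyphenyl)oxirane | COc1ccc(C2CO2)cc1OC
F6 | step 2 | rac-2-[2-(3,4-dimethoxyphenyl)-2-hydroxyethoxy]-4-[(3-methylbut-2-en-1-yl)oxy]benzaldehyde | COc1ccc(C(O)COc2cc(OCC=C(C)C)ccc2C=O)cc1OC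
F0 | step 1 | none | none
A1 | alternative 1 | 1-(2,4-dihydroxyphenyl)-2-(3,4-dimethoxyphenyl)ethan-1-one | COc1ccc(CC(=O)c2ccc(O)cc2O)cc1OC
A2 | alternative 1 | 7-hydroxy-3-(3,4-dimethoxyphenyl)-4H-chromen-4-one | COc1ccc(-c2coc3cc(O)ccc3c2=O)cc1OC
A3 | alternative 2 | 1-{2-hydroxy-4-[(3-methylbut-2-en-1-yl)oxy]phenyl}ethan-1-one | CC(=O)c1ccc(OCC=C(C)C)cc1O
A4 | alternative 2 | (E)-3-(dimethylamino)-1-{2-hydroxy-4-[(3-methylbut-2-en-1-yl)oxy]phenyl}prop-2-en-1-one | CN(C)/C=C/C(=O)c1ccc(OCC=C(C)C)cc1O
A5 | alternative 2 | 3-iodo-7-[(3-methylbut-2-en-1-yl)oxy]-4H-chromen-4-one | CC(C)=CCOc1ccc2c(c1)occ(I)c2=O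
A6 | alternative 3 | (E)-3-(3,4-dimethoxyphenyl)-1-{2-hydroxy-4-[(3-methylbut-2-en-1-yl)oxy]phenyl}prop-2-en-1-one | COc1ccc(/C=C/C(=O)c2ccc(OCC=C(C)C)cc2O)cc1OC
A7 | alternative 3 | rac-2-(3,4-dimethoxyphenyl)-1-{2-hydroxy-4-[(3-methylbut-2-en-1-yl)oxy]phenyl}-3,3-dimethoxypropan-1-one | COc1ccc(C(C(OC)OC)C(=O)c2ccc(OCC=C(C)C)cc2O)cc1OC
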